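A curve that falls and bends tempts one to read it as a decay with one constant, and that is the pitfall in this flask, whose left-handed substrate, followed so far as the north run, gives a first-order constant of 0.155 h⁻¹ at 2.00 h but 0.130 h⁻¹ at 5.00 h.

all flasks: left-handed substrate 0.020 M; right-handed substrate 0.020 M; free catalyst 0.2 mol%

| charge | partner | remark | time |
|---|---|---|---|
| north | 1 equiv | the very flask that is asked about, followed so far |  |
| flask | 1.00 equiv |  | 25 h |

- north (time / h: left-handed substrate / %, right-handed substrate / %, left-handed product / %): 0.250: 48.5, 49.5, 1.6; 0.833: 45.0, 50.6, 7.5; 1.33: 39.7, 50.6, 10.5; 2.00: 36.7, 48.0, 14.3; 3.00: 31.5, 49.6, 17.1; 4.00: 28.8, 50.2, 22.2; 5.00: 26.1, 47.7, 23.5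

(each reading ± 1 percentage point)

- free catalyst is single-handed; left-handed substrate and right-handed substrate are mirror images of each other, charged as a racemate, each of them at the stated concentration
- the earlier runs were read with a standard deviation of 1 percentage point
- an excess is the difference of the two amounts in percent of their sum
- an excess is below zero if the other one leads

- part of the left-handed substrate and right-handed substrate charged together that has reacted at 25 h
- excess of left-handed product over right-handed product in the product at 25 h
- excess of right-handed substrate over left-handed substrate among what is left of the two at 25 h

Who is used up alongside it? At 5.00 h the left-handed substrate has lost 24 percentage points of the two together and the left-handed product reads 23.5%, so with partner charged at 1.00 equiv I take the fraction of partner left as equal to u, the fraction of its own charge of left-handed substrate left.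

Then follow one left-handed molecule: what are its chances? If its chance per hour is proportional to the partner left, it is u/τ, and the reciprocal of u climbs in a straight line with slope one over τ.

What is τ? The reading at 5.00 h means u = 52.2%, which gives 5.46 h, the meeting time, the hours in which the reciprocal of u rises by one. The reading at 2.00 h gives 5.52 h, so this constant holds still where the decay constant drifted.

And the weak spot, the right-handed substrate? It reads 50.2% and 47.7% at the last two times, with a scatter of 1 point, so I can read no sure loss from it and leave it out of the balance of partner, which makes my reckoning for the left-handed substrate 17.9% of its own charge at 25 h, or 8.95% of the two together.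

The forecast, “This fits partner depletion”, takes 8% of the two together instead, and states 45.5% reacted, 85% for the product and 71% for the substrate.

The flask gives 45.4%, 85.8% and 71.4%, each within the margin of the forecast.

    free catalyst + left-handed substrate ⇌ catalyst intermediate A (K = 110 L mol⁻¹, k = 40000 L mol⁻¹ h⁻¹)
    partner + catalyst intermediate A → free catalyst + left-handed product (k = 17000 L mol⁻¹ h⁻¹)
    free catalyst ⇌ dormant form (K = 1.70, k = 2.70 h⁻¹)
    2 free catalyst ⇌ resting dimer, settled at all times (K = 25000 L mol⁻¹)
    free catalyst + right-handed substrate ⇌ catalyst intermediate B (K = 37.0 L mol⁻¹, k = 7.00 × 10⁵ L mol⁻¹ h⁻¹)
    partner + catalyst intermediate B → free catalyst + right-handed product (k = 1300 L mol⁻¹ h⁻¹)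

At 3.84 h catalyst intermediate A falls back 1.9 times faster than it goes on. A bound left-handed substrate molecule therefore passes the fork to left-handed product with a chance of 0.345. On the meeting time of 5.46 h, this flask was reckoned to keep 17.9% of its left-handed substrate and keeps 16%. The neighbour flask with 0.400 equiv of partner, the limiting reagent there, is down to 0.82% of its partner; with the gap between the two fractions held at 0.600, the same clock reckons 61.6% of its left-handed substrate, and it holds 62%.

The numbers in the tables are calculated with constants of no real substance; noise was put on by code.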